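**Retrosynthetic overview**

1. Numbering: ring C1 (angelate, S), C2=C3 (CH3 on C3), C4 (OAc, R), C5, C6 (S); chain C7 (CH3, R), C8, C9 (OAc, R), C10=C11. The two ring oxygens are cis to each other and trans to the C6 chain.
2. Feature: C7 carries a methyl group and C8 is a CH2 beside carbonyl-level C9. C7–CH3 and C8–C9 are therefore cut together: methyl and aluminium add across a C7=C8 vinyl group on C6, and the C8–Al bond is acylated by 3-methylbut-2-enoyl chloride.
3. After the key step: C9 ketone to the (9R)-carbinol and its acetate, C1 silyl ether to the angelate, C4 silyl ether to the acetate.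
4. Before it: the bis-silylated vinylcyclohexenediol comes from the quinone monoketal of 4-methoxy-2-methylphenol by rhodium-catalysed asymmetric vinyl addition (sets C6), reduction at C4, ketal hydrolysis and reduction at C1.
5. Ring order: the only ring is the six-membered carbocycle of the starting phenol; no ring is formed in the route.

Key step: step 8

Remark (assumption): the catalyst antipodes are identified by their behaviour with simple substrates. (S)-BINAP/rhodium is taken as the one giving (S)-3-substituted cyclohexanones from cyclohex-2-enone, and (+)-(NMI)2ZrCl2 as the one giving (S)-2-methylalkyl alanes from alk-1-enes. The numbers C1–C11 defined above are used for all intermediates.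

**Route**

Step 1
Reactants: 1 4-methoxy-2-methylphenol
Product: 2 4,4-dimethoxy-2-methylcyclohexa-2,5-dien-1-one
Conditions: PhI(OAc)2, MeOH, 0 °C
Reagents that add atoms: methanol, CO
Why: Oxidative dearomatisation of a para-methoxyphenol, in which methanol traps the activated ring at the methoxy-bearing carbon to give the quinone monoketal (carbonyl carbon = C4, ketal carbon = C1); no stereocentre is formed.

Step 2
Reactants: 2 4,4-dimethoxy-2-methylcyclohexa-2,5-dien-1-one; 3 potassium vinyltrifluoroborate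
Product: 4 (5S)-5-ethenyl-4,4-dimethoxy-2-methylcyclohex-2-en-1-one
Conditions: [Rh(cod)2]BF4 (3 mol%), (S)-BINAP, Et3N, toluene/H2O, 23 °C
Reagents that add atoms: none
Why: Rhodium-catalysed asymmetric conjugate addition (Hayashi–Miyaura reaction) of the vinyl group to C6 of the unsubstituted enone arm, the methyl-bearing arm being too hindered for insertion; the (S)-BINAP–rhodium complex sets C6 with the facial sense it shows for cyclohex-2-enone.

Step 3
Reactants: 4 (5S)-5-ethenyl-4,4-dimethoxy-2-methylcyclohex-2-en-1-one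
Product: 5 (1R,5S)-5-ethenyl-4,4-dimethoxy-2-methylcyclohex-2-en-1-ol (4R,6S in the numbering above; hydroxyl trans to vinyl)
Conditions: (S)-2-methyl-CBS-oxazaborolidine (20 mol%), catecholborane, toluene, −78 °C
Reagents that add atoms: none
Why: Corey–Bakshi–Shibata reduction, in which the oxazaborolidine treats the branched C3 alkenyl arm as the large group and delivers hydride to the face that places the hydroxyl trans to the C6 vinyl group, against the ring's own preference for the cis alcohol; catecholborane should not hydroborate the vinyl group.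

Step 4
Reactants: 5 (1R,5S)-5-ethenyl-4,4-dimethoxy-2-methylcyclohex-2-en-1-ol
Product: 6 tert-butyl{[(1R,5S)-5-ethenyl-4,4-dimethoxy-2-methylcyclohex-2-en-1-yl]oxy}dimethylsilane
Conditions: TBSCl, imidazole, DMF, 23 °C
Reagents that add atoms: tert-butyldimethylsilyl chloride, CC(C)(C)[Si](C)(C)Cl
Why: Standard silylation of a secondary allylic alcohol under neutral conditions that leave the dimethyl ketal intact; no stereocentre is touched.

Step 5
Reactants: 6 tert-butyl{[(1R,5S)-5-ethenyl-4,4-dimethoxy-2-methylcyclohex-2-en-1-yl]oxy}dimethylsilane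
Product: 7 (4R,6S)-4-[(tert-butyldimethylsilyl)oxy]-6-ethenyl-3-methylcyclohex-2-en-1-one
Conditions: PPTS (cat.), acetone/H2O, 23 °C
Reagents that add atoms: water, O
Why: Acid-catalysed hydrolysis of the allylic dimethyl ketal through the conjugated oxocarbenium ion to the C1 enone; the acid is mild enough to keep the secondary silyl ether and should not enolise the ketone towards C6.

Step 6
Reactants: 7 (4R,6S)-4-[(tert-butyldimethylsilyl)oxy]-6-ethenyl-3-methylcyclohex-2-en-1-one
Product: 8 (1S,4R,6S)-4-[(tert-butyldimethylsilyl)oxy]-6-ethenyl-3-methylcyclohex-2-en-1-ol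
Conditions: NaBH4, CeCl3·7H2O, MeOH, −78 °C
Reagents that add atoms: none
Why: Luche 1,2-reduction, in which hydride attacks C1 axially on the half-chair with the C6 vinyl group equatorial and the C4 silyloxy group pseudoaxial, anti to that silyloxy group, so the hydroxyl ends trans to vinyl and cis to the C4 oxygen.

Step 7
Reactants: 8 (1S,4R,6S)-4-[(tert-butyldimethylsilyl)oxy]-6-ethenyl-3-methylcyclohex-2-en-1-ol
Product: 9 (1S,4R,6S)-4-[(tert-butyldimethylsilyl)oxy]-6-ethenyl-3-methyl-1-[(triethylsilyl)oxy]cyclohex-2-ene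
Conditions: TESCl, imidazole, DMF, 0 → 23 °C
Reagents that add atoms: chlorotriethylsilane, CC[Si](CC)(CC)Cl
Why: Standard silylation at oxygen, giving a C1 ether that can later be removed in the presence of the C4 tert-butyldimethylsilyl ether; no stereocentre is touched.

Step 8
Reactants: 9 (1S,4R,6S)-4-[(tert-butyldimethylsilyl)oxy]-6-ethenyl-3-methyl-1-[(triethylsilyl)oxy]cyclohex-2-ene; 10 trimethylaluminium; 11 3-methylbut-2-enoyl chloride
Product: 14 (6R)-6-[(1S,2S,5R)-5-[(tert-butyldimethylsilyl)oxy]-4-methyl-2-[(triethylsilyl)oxy]cyclohex-3-en-1-yl]-2-methylhept-2-en-4-one, via dimethylalkylalane 12 (not isolated), via alkylzinc chloride 13 (not isolated)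
Conditions: 10 (3 equiv), (+)-(NMI)2ZrCl2 [(+)-bis(1-neomenthylindenyl)zirconium dichloride, 5 mol%], methylaluminoxane (MeAlO)n, CH2Cl2, 0 → 23 °C; volatiles and excess 10 removed in vacuo; then ZnCl2 (3 equiv), Pd(PPh3)4 (5 mol%), 11 (excess), THF, 0 → 23 °C
Reagents that add atoms: zinc chloride, Cl[Zn]Cl (its atoms stand only in intermediate 13)
Why: The cationic methylzirconocene formed from (+)-(NMI)2ZrCl2 and 10 inserts the C7=C8 vinyl group with methyl on C7 and zirconium on C8, and exchange with aluminium releases the β-branched primary alane 12 (zirconium-catalysed asymmetric carboalumination); ZnCl2 then takes the alkyl group over as 13, zerovalent palladium adds oxidatively to 11, the alkyl group passes to the acyl complex of divalent palladium and reductive elimination forms C8–C9 (Negishi acylation). The closest known reaction types are this carboalumination followed in the same flask by palladium-catalysed cross-coupling of the alane through zinc, and the palladium-catalysed ketone synthesis from alkylzinc or alkylaluminium reagents and acid chlorides. No ring is closed. C7 is the only new stereocentre and is set by the chiral zirconocene, the antipode being the one that gives the (S)-2-methylalkyl metal from a simple alk-1-ene (7R after acylation); the substrate should reinforce it, since with C6–H eclipsing the alkene the open face is the one turned away from C1 and its silyloxy group. The step needs chemoselectivity for the monosubstituted alkene over the trisubstituted C2=C3 alkene, which the hindered zirconocene does not insert, and metal at the terminal carbon, which is the normal regiochemistry of the insertion. Both silyl ethers are inert to 10, and the ketone appears only at the end, in THF, where the aluminium and zinc halides left over should not add to it.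

Step 9
Reactants: 14 (6R)-6-[(1S,2S,5R)-5-[(tert-butyldimethylsilyl)oxy]-4-methyl-2-[(triethylsilyl)oxy]cyclohex-3-en-1-yl]-2-methylhept-2-en-4-one
Product: 15 (4R,6R)-6-[(1S,2S,5R)-5-[(tert-butyldimethylsilyl)oxy]-4-methyl-2-[(triethylsilyl)oxy]cyclohex-3-en-1-yl]-2-methylhept-2-en-4-ol (9R)
Conditions: (S)-2-methyl-CBS-oxazaborolidine (20 mol%), catecholborane, toluene, −78 °C
Reagents that add atoms: none
Why: Corey–Bakshi–Shibata 1,2-reduction of the enone, in which the 2-methylprop-1-enyl group, held s-cis and shielding its side of the carbonyl, acts as the large group and the C8 methylene as the small one, so the (S)-catalyst should deliver hydride to the face that gives 9R.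

Step 10
Reactants: 15 (4R,6R)-6-[(1S,2S,5R)-5-[(tert-butyldimethylsilyl)oxy]-4-methyl-2-[(triethylsilyl)oxy]cyclohex-3-en-1-yl]-2-methylhept-2-en-4-ol
Product: 16 (4R,6R)-6-[(1S,2S,5R)-5-[(tert-butyldimethylsilyl)oxy]-4-methyl-2-[(triethylsilyl)oxy]cyclohex-3-en-1-yl]-2-methylhept-2-en-4-yl acetate
Conditions: Ac2O, pyridine, DMAP (cat.), CH2Cl2, 0 → 23 °C
Reagents that add atoms: acetic anhydride, CC(=O)OC(C)=O
Why: Nucleophile-catalysed acylation at oxygen of the only free hydroxyl, with retention at C9.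

Step 11
Reactants: 16 (4R,6R)-6-[(1S,2S,5R)-5-[(tert-butyldimethylsilyl)oxy]-4-methyl-2-[(triethylsilyl)oxy]cyclohex-3-en-1-yl]-2-methylhept-2-en-4-yl acetate
Product: 17 (4R,6R)-6-[(1S,2S,5R)-5-[(tert-butyldimethylsilyl)oxy]-2-hydroxy-4-methylcyclohex-3-en-1-yl]-2-methylhept-2-en-4-yl acetate
Conditions: PPTS (cat.), MeOH/CH2Cl2, 0 °C
Reagents that add atoms: none
Why: Acid-catalysed methanolysis of a silyl ether, in which the triethylsilyl ether is cleaved far faster than the bulkier tert-butyldimethylsilyl ether, so only C1–OH is freed while the acetate stays.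

Step 12
Reactants: 17 (4R,6R)-6-[(1S,2S,5R)-5-[(tert-butyldimethylsilyl)oxy]-2-hydroxy-4-methylcyclohex-3-en-1-yl]-2-methylhept-2-en-4-yl acetate; 18 angelic acid
Product: 20 (1S,4R,6S)-6-[(2R,4R)-4-acetoxy-6-methylhept-5-en-2-yl]-4-[(tert-butyldimethylsilyl)oxy]-3-methylcyclohex-2-en-1-yl (2Z)-2-methylbut-2-enoate, via angelic 2,4,6-trichlorobenzoic anhydride 19 (not isolated)
Conditions: 18, 2,4,6-trichlorobenzoyl chloride, Et3N, toluene, 23 °C; then 17, 80 °C
Reagents that add atoms: 2,4,6-trichlorobenzoyl chloride, O=C(Cl)c1c(Cl)cc(Cl)cc1Cl (its atoms stand only in intermediate 19)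
Why: Yamaguchi esterification through the mixed anhydride, run without a nucleophilic catalyst so that the Z geometry of the angelate should be kept; acylation at oxygen leaves C1 unchanged.

Step 13
Reactants: 20 (1S,4R,6S)-6-[(2R,4R)-4-acetoxy-6-methylhept-5-en-2-yl]-4-[(tert-butyldimethylsilyl)oxy]-3-methylcyclohex-2-en-1-yl (2Z)-2-methylbut-2-enoate
Product: 21 (1S,4R,6S)-6-[(2R,4R)-4-acetoxy-6-methylhept-5-en-2-yl]-4-hydroxy-3-methylcyclohex-2-en-1-yl (2Z)-2-methylbut-2-enoate
Conditions: HF·pyridine, pyridine, THF, 0 → 23 °C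
Reagents that add atoms: none
Why: Fluoride-mediated desilylation under buffered, weakly acidic conditions, which avoid a free alkoxide that could move an acyl group or isomerise the angelate.

Step 14
Reactants: 21 (1S,4R,6S)-6-[(2R,4R)-4-acetoxy-6-methylhept-5-en-2-yl]-4-hydroxy-3-methylcyclohex-2-en-1-yl (2Z)-2-methylbut-2-enoate
Product: 22 (1S,4R,6S)-4-acetoxy-6-[(2R,4R)-4-acetoxy-6-methylhept-5-en-2-yl]-3-methylcyclohex-2-en-1-yl (2Z)-2-methylbut-2-enoate (CNP0417294.1)
Conditions: Ac2O, pyridine, DMAP (cat.), CH2Cl2, 23 °C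
Reagents that add atoms: acetic anhydride, CC(=O)OC(C)=O
Why: Nucleophile-catalysed acylation of the C4 allylic alcohol at oxygen, with retention at C4, completing the target.

**Compound list**

1 | 4-methoxy-2-methylphenol | COc1ccc(O)c(C)c1 | starting material
2 | 4,4-dimethoxy-2-methylcyclohexa-2,5-dien-1-one | COC1(OC)C=CC(=O)C(C)=C1 | intermediate
3 | potassium vinyltrifluoroborate | C=C[B-](F)(F)F.[K+] | starting material
4 | (5S)-5-ethenyl-4,4-dimethoxy-2-methylcyclohex-2-en-1-one | COC1(OC)C=C(C)C(=O)C[C@H]1C=C | intermediate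
5 | (1R,5S)-5-ethenyl-4,4-dimethoxy-2-methylcyclohex-2-en-1-ol | COC1(OC)C=C(C)[C@H](O)C[C@H]1C=C | intermediate
6 | tert-butyl{[(1R,5S)-5-ethenyl-4,4-dimethoxy-2-methylcyclohex-2-en-1-yl]oxy}dimethylsilane | COC1(OC)C=C(C)[C@H](O[Si](C)(C)C(C)(C)C)C[C@H]1C=C | intermediate
7 | (4R,6S)-4-[(tert-butyldimethylsilyl)oxy]-6-ethenyl-3-methylcyclohex-2-en-1-one | O=C1C=C(C)[C@H](O[Si](C)(C)C(C)(C)C)C[C@H]1C=C | intermediate
8 | (1S,4R,6S)-4-[(tert-butyldimethylsilyl)oxy]-6-ethenyl-3-methylcyclohex-2-en-1-ol | O[C@@H]1C=C(C)[C@H](O[Si](C)(C)C(C)(C)C)C[C@H]1C=C | intermediate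
9 | (1S,4R,6S)-4-[(tert-butyldimethylsilyl)oxy]-6-ethenyl-3-methyl-1-[(triethylsilyl)oxy]cyclohex-2-ene | CC[Si](CC)(CC)O[C@@H]1C=C(C)[C@H](O[Si](C)(C)C(C)(C)C)C[C@H]1C=C | intermediate
10 | trimethylaluminium | C[Al](C)C | starting material
11 | 3-methylbut-2-enoyl chloride | CC(C)=CC(Cl)=O | starting material
12 | dimethyl{(2S)-2-[(1S,2S,5R)-5-[(tert-butyldimethylsilyl)oxy]-4-methyl-2-[(triethylsilyl)oxy]cyclohex-3-en-1-yl]propyl}alane (C7 as in the target; descriptor S because C8 carries the metal) | CC[Si](CC)(CC)O[C@@H]1C=C(C)[C@H](O[Si](C)(C)C(C)(C)C)C[C@H]1[C@H](C)C[Al](C)C | intermediate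
13 | {(2S)-2-[(1S,2S,5R)-5-[(tert-butyldimethylsilyl)oxy]-4-methyl-2-[(triethylsilyl)oxy]cyclohex-3-en-1-yl]propyl}zinc chloride | CC[Si](CC)(CC)O[C@@H]1C=C(C)[C@H](O[Si](C)(C)C(C)(C)C)C[C@H]1[C@H](C)C[Zn]Cl | intermediate
14 | (6R)-6-[(1S,2S,5R)-5-[(tert-butyldimethylsilyl)oxy]-4-methyl-2-[(triethylsilyl)oxy]cyclohex-3-en-1-yl]-2-methylhept-2-en-4-one | CC[Si](CC)(CC)O[C@@H]1C=C(C)[C@H](O[Si](C)(C)C(C)(C)C)C[C@H]1[C@H](C)CC(=O)C=C(C)C | intermediate
15 | (4R,6R)-6-[(1S,2S,5R)-5-[(tert-butyldimethylsilyl)oxy]-4-methyl-2-[(triethylsilyl)oxy]cyclohex-3-en-1-yl]-2-methylhept-2-en-4-ol | CC[Si](CC)(CC)O[C@@H]1C=C(C)[C@H](O[Si](C)(C)C(C)(C)C)C[C@H]1[C@H](C)C[C@H](C=C(C)C)O | intermediate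
16 | (4R,6R)-6-[(1S,2S,5R)-5-[(tert-butyldimethylsilyl)oxy]-4-methyl-2-[(triethylsilyl)oxy]cyclohex-3-en-1-yl]-2-methylhept-2-en-4-yl acetate | CC[Si](CC)(CC)O[C@@H]1C=C(C)[C@H](O[Si](C)(C)C(C)(C)C)C[C@H]1[C@H](C)C[C@H](C=C(C)C)OC(C)=O | intermediate
17 | (4R,6R)-6-[(1S,2S,5R)-5-[(tert-butyldimethylsilyl)oxy]-2-hydroxy-4-methylcyclohex-3-en-1-yl]-2-methylhept-2-en-4-yl acetate | O[C@@H]1C=C(C)[C@H](O[Si](C)(C)C(C)(C)C)C[C@H]1[C@H](C)C[C@H](C=C(C)C)OC(C)=O | intermediate
18 | angelic acid, (2Z)-2-methylbut-2-enoic acid | C/C=C(/C)C(=O)O | starting material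
19 | (2Z)-2-methylbut-2-enoic 2,4,6-trichlorobenzoic anhydride | C/C=C(/C)C(=O)OC(=O)c1c(Cl)cc(Cl)cc1Cl | intermediate
20 | (1S,4R,6S)-6-[(2R,4R)-4-acetoxy-6-methylhept-5-en-2-yl]-4-[(tert-butyldimethylsilyl)oxy]-3-methylcyclohex-2-en-1-yl (2Z)-2-methylbut-2-enoate | C/C=C(/C)C(=O)O[C@@H]1C=C(C)[C@H](O[Si](C)(C)C(C)(C)C)C[C@H]1[C@H](C)C[C@H](C=C(C)C)OC(C)=O | intermediate
21 | (1S,4R,6S)-6-[(2R,4R)-4-acetoxy-6-methylhept-5-en-2-yl]-4-hydroxy-3-methylcyclohex-2-en-1-yl (2Z)-2-methylbut-2-enoate | C/C=C(/C)C(=O)O[C@@H]1C=C(C)[C@H](O)C[C@H]1[C@H](C)C[C@H](C=C(C)C)OC(C)=O | intermediate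
22 | (1S,4R,6S)-4-acetoxy-6-[(2R,4R)-4-acetoxy-6-methylhept-5-en-2-yl]-3-methylcyclohex-2-en-1-yl (2Z)-2-methylbut-2-enoate | C/C=C(/C)C(=O)O[C@@H]1C=C(C)[C@H](OC(C)=O)C[C@H]1[C@H](C)C[C@H](C=C(C)C)OC(C)=O | target

**Step count**

Total: 14 steps. Longest linear sequence: 14 steps (1 to 22).

**Steps most likely to fail**

Step 8. Two processes may go wrong. The branched alkyl group may pass from aluminium and zinc to the acylpalladium complex more slowly than the methyl groups. The acid chloride, activated by the aluminium and zinc halides, may also cleave the triethylsilyl ether by acylation. The fallback keeps the carboalumination but separates the ketone-forming bond from the alane. It sets out from 9: alane 12 is made as in step 8 and cleaved with iodine (THF, −30 → 0 °C) to the primary iodide (1S,4R,6S)-4-[(tert-butyldimethylsilyl)oxy]-6-[(2S)-1-iodopropan-2-yl]-3-methyl-1-[(triethylsilyl)oxy]cyclohex-2-ene F1. In a second flask 11 is converted with N,O-dimethylhydroxylamine hydrochloride and pyridine (CH2Cl2, 0 °C) into N-methoxy-N,3-dimethylbut-2-enamide F2. Iodine–lithium exchange of F1 with tert-butyllithium (2 equiv, Et2O/pentane, −78 °C) should give the primary alkyllithium F3, which adds to F2 to form a chelated adduct and, after aqueous work-up, the ketone (Weinreb ketone synthesis). The fallback comes back to the route at 14.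

Step 3. Facial selectivity may be poor because the oxazaborolidine has to act against the ring's preference for axial hydride delivery, which leads to the cis alcohol. The fallback uses that preference and then inverts. It sets out from 4: NaBH4/CeCl3·7H2O in MeOH at −78 °C should give the cis alcohol (1S,5S)-5-ethenyl-4,4-dimethoxy-2-methylcyclohex-2-en-1-ol F4. Mitsunobu reaction with 4-nitrobenzoic acid, PPh3 and diisopropyl azodicarboxylate (THF, 0 °C) inverts the carbinol carbon to give (1R,5S)-5-ethenyl-4,4-dimethoxy-2-methylcyclohex-2-en-1-yl 4-nitrobenzoate F5. Methanolysis with K2CO3 in MeOH then frees the trans alcohol. The fallback comes back to the route at 5.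

Step 9. The oxazaborolidine may discriminate poorly between the 2-methylprop-1-enyl group and the β-branched C8 methylene, giving both C9 epimers. The fallback gives up reagent control in favour of separation and recycling. It sets out from 14: NaBH4/CeCl3·7H2O in MeOH at −78 °C should give 15 together with its C9 epimer (4S,6R)-6-[(1S,2S,5R)-5-[(tert-butyldimethylsilyl)oxy]-4-methyl-2-[(triethylsilyl)oxy]cyclohex-3-en-1-yl]-2-methylhept-2-en-4-ol F6. The two are diastereomers and should separate by chromatography. F6 is oxidised back to 14 with MnO2 (CH2Cl2, 23 °C) and reduced again. The fallback comes back to the route at 15.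

**Further compounds**

F1 | step 8 | (1S,4R,6S)-4-[(tert-butyldimethylsilyl)oxy]-6-[(2S)-1-iodopropan-2-yl]-3-methyl-1-[(triethylsilyl)oxy]cyclohex-2-ene | CC[Si](CC)(CC)O[C@@H]1C=C(C)[C@H](O[Si](C)(C)C(C)(C)C)C[C@H]1[C@H](C)CI
F2 | step 8 | N-methoxy-N,3-dimethylbut-2-enamide | CON(C)C(=O)C=C(C)C
F3 | step 8 | {(2R)-2-[(1S,2S,5R)-5-[(tert-butyldimethylsilyl)oxy]-4-methyl-2-[(triethylsilyl)oxy]cyclohex-3-en-1-yl]propyl}lithium | CC[Si](CC)(CC)O[C@@H]1C=C(C)[C@H](O[Si](C)(C)C(C)(C)C)C[C@H]1[C@H](C)C[Li]
F4 | step 3 | (1S,5S)-5-ethenyl-4,4-dimethoxy-2-methylcyclohex-2-en-1-ol | COC1(OC)C=C(C)[C@@H](O)C[C@H]1C=C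
F5 | step 3 | (1R,5S)-5-ethenyl-4,4-dimethoxy-2-methylcyclohex-2-en-1-yl 4-nitrobenzoate | COC1(OC)C=C(C)[C@H](OC(=O)c2ccc(cc2)[N+](=O)[O-])C[C@H]1C=C
F6 | step 9 | (4S,6R)-6-[(1S,2S,5R)-5-[(tert-butyldimethylsilyl)oxy]-4-methyl-2-[(triethylsilyl)oxy]cyclohex-3-en-1-yl]-2-methylhept-2-en-4-ol | CC[Si](CC)(CC)O[C@@H]1C=C(C)[C@H](O[Si](C)(C)C(C)(C)C)C[C@H]1[C@H](C)C[C@@H](C=C(C)C)O
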